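D is slow to show itself: at 50.0 min of Sunday's run it reads 0.9% against a scatter of 0.5 percentage points, while L has fallen to 82.3%.

| flask | L | E | remark | time |
|---|---|---|---|---|
| Tuesday's | 0.25 M | 2 M | run made earlier |  |
| Friday's | 1 M | 2 M | run made earlier |  |
| Sunday's | 0.50 M | 3 M | run made earlier |  |
| north-east | 0.50 M | 2.00 M |  | 6.0 h |
| north-west | 0.50 M | 2.00 M |  | 3.0 h |
| north | 0.50 M | 2.00 M |  | 1.5 h |

| run | time / min | L / % | D / % |
|---|---|---|---|
| Tuesday's | 5.00 | 98.6 | 0.5 |
| Tuesday's | 15.0 | 97.2 | 0 |
| Tuesday's | 25.0 | 94.7 | 0.2 |
| Tuesday's | 40.0 | 91.7 | 0.3 |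
| Tuesday's | 50.0 | 90.5 | 0 |
| Friday's | 5.00 | 95.7 | 0.2 |
| Friday's | 15.0 | 89.7 | 0 |
| Friday's | 25.0 | 82.5 | 0 |
| Friday's | 40.0 | 73.8 | 0.1 |
| Friday's | 50.0 | 69.9 | 0.7 |
| Sunday's | 4.00 | 98.2 | 0.5 |
| Sunday's | 8.00 | 96.7 | 0.2 |
| Sunday's | 15.0 | 94.2 | 0 |
| Sunday's | 30.0 | 88.9 | 0 |
| Sunday's | 50.0 | 82.3 | 0.9 |

(each reading ± 0.5 percentage points)

1. which of these there is most of at the end, counted by the L in it, north-east (L / D)
2. which of these there is most of at the end, counted by the L in it, north-west (L / D)
3. which of these there is most of at the end, counted by the L in it, north (L / D)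
4. the largest of these amounts at the end, in percent of the L charged, north-east
5. the largest of these amounts at the end, in percent of the L charged, north-west
6. the largest of these amounts at the end, in percent of the L charged, north

- percent here means L units held: one J counts as two
- on the list of suspects stand: L + E + D -> 2 D; L + E -> D; E <-> G; 2 L -> J

Build the flask up one step at a time. Begin with the suspect in which two L join to J: L then falls at a constant s times [L] squared, and this second-order rate integrates in closed form, so 1/[L] climbs on a straight line. Friday's run, where L fell furthest, gives 0.517 L mol⁻¹ h⁻¹; this is the dimer slope, the climb of 1/[L] per hour. With c the charge of L and t the time, the fraction of L left is f = 1/(1 + s c t). That gives 72.1% in north, 56.3% in north-west and 39.2% in north-east.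

Now add E and G. E is not read, but Sunday's run, which differs from Friday's in E (3 M against 2 M) and in L as well, gives a slope of 0.516 L mol⁻¹ h⁻¹, so I leave the numbers as they stand. Tuesday's run, at the same E and a quarter of Friday's L, gives 0.504 L mol⁻¹ h⁻¹, which fits the same order within the scatter.

Last add the paths to D, direct and by autocatalysis. D stays near the scatter in these runs, and Sunday's last reading of it is far less than the L lost by then, so they take little from L there. My reckoning keeps L largest in each flask, but north-east runs 7.20 times as long as the last reading, so its risk lies in north-east.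

The forecast has L largest at 71% in north and 52% in north-west. In north-east it parts from mine and names D at 50%, saying of that call: “This last call is uncertain.”

The flask gives L largest in north at 72.7%, in north-west at 57.0%, and L in north-east at 39.6%.

    L + E + D → 2 D (k = 0.800 L² mol⁻² h⁻¹)
    L + E → D (k = 2.20 × 10⁻⁴ L mol⁻¹ h⁻¹)
    E ⇌ G (K = 0.130, k = 0.280 h⁻¹)
    2 L → J (k = 0.250 L mol⁻¹ h⁻¹)

North-east is the point of parting: the law's 39.2% stands beside L at 39.6%, and D is 0.701% where the forecast had 50%. Through those 6.0 h two L joined to J, which reached 59.7%, and at the end E stood at 88% of its charge beside 0.230 M of G, an exchange that moved L little. Left until 60.0 h, north-east holds D at 17.5% and L at 0.164%.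

Read the north flask at 4.0 h instead: the dimer slope gives f = 49.2%. The computed flask holds 49.8% of L.

Readings and results were computed for substances that don't exist; the scatter is artificial.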